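**Plan**

- Retrosynthetic cuts, in order: the two phenolic C–O bonds at Ar-C3 and Ar-C5 (back through C–B to C–H), the acetate C–O bond at C2, the C3–C4 bond of the chain (terminal oxirane plus decyl Grignard), and the oxirane back to L-phenylalanine.
- Forward: L-phenylalanine → (S)-hydroxy acid → (S)-diol → (S)-2-benzyloxirane; the decyl chain is joined at C3–C4 by CuI-catalysed Grignard opening; O-acetylation; double meta C–H borylation; oxidation of both C–B bonds. No ring of the target is built: the benzene ring comes from phenylalanine and the oxirane is only a transient three-membered ring.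
- Enabling feature: on the benzene ring the chain (Ar-C1) and the two oxygens (Ar-C3, Ar-C5) are mutually meta. These are the C–H bonds a sterically ruled iridium borylation of a monoalkylbenzene reaches, because the chain shuts Ar-C2 and Ar-C6. The PhCH2–CH(O) unit (C1–C2) is the side chain and α-carbon of phenylalanine.
- Stereochemistry: C2 is the α-carbon of L-phenylalanine. Diazotisation goes with retention and the C2–O bond is never broken afterwards. The descriptor changes from S to R only when the former carboxyl carbon (C3) becomes an alkyl carbon ranked below the benzyl carbon.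

Key step: step 6

Remark on the chemistry: the first borylation of a monoalkylbenzene is assumed to fall on the meta and para C–H bonds in roughly statistical proportion, with none at ortho; the route is sized on that basis.

**Route**

Step 1
Reactants: 1 L-phenylalanine
Product: 2 (S)-2-hydroxy-3-phenylpropanoic acid
Conditions: NaNO2, 1 M aq. H2SO4, 0 °C to rt
Reagents that add atoms: water, O
Why: Diazotisation of the α-amino acid gives a diazonium ion whose nitrogen is displaced by the neighbouring carboxylate to an α-lactone that water reopens at the same carbon, so two inversions add up to retention and the (S) centre of 1 becomes the (S) centre of 2.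

Step 2
Reactants: 2 (S)-2-hydroxy-3-phenylpropanoic acid
Product: 3 (S)-3-phenylpropane-1,2-diol
Conditions: LiAlH4, THF, 0 °C to reflux; H2O, aq. NaOH work-up
Reagents that add atoms: none
Why: LiAlH4 reduction of a carboxylic acid to the primary alcohol, during which the stereocentre sits as an alkoxide beside the carboxylate and has no pathway to epimerise, so (S) is kept.

Step 3
Reactants: 3 (S)-3-phenylpropane-1,2-diol
Product: 5 (S)-2-benzyloxirane, via (S)-2-hydroxy-3-phenylpropyl tosylate 4 (not isolated)
Conditions: TsCl (1.05 equiv), Bu2SnO (2 mol%), Et3N, CH2Cl2, 0 °C to rt; then K2CO3, MeOH, rt; careful concentration (volatile product)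
Reagents that add atoms: 4-methylbenzenesulfonyl chloride, Cc1ccc(cc1)S(=O)(=O)Cl (its atoms are carried by 4 only and leave on ring closure; 5 keeps none)
Why: Bu2SnO forms a stannylene acetal that passes the sulfonyl group to the primary oxygen only (tin-catalysed regioselective monotosylation), and carbonate then closes the oxirane by intramolecular Williamson displacement at C1, so the C2–O bond is never broken and the (S) configuration is retained.

Step 4
Reactants: 5 (S)-2-benzyloxirane; 6 1-bromodecane
Product: 8 (R)-1-phenyltridecan-2-ol, via decylmagnesium bromide 7 (not isolated)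
Conditions: 6, Mg, THF, 40 °C; then CuI (10 mol%), 5, THF, −30 °C to 0 °C; aq. NH4Cl
Reagents that add atoms: magnesium, [Mg] (carried by 7 only; 8 keeps none)
Why: Grignard formation from 6 followed by CuI-catalysed SN2 opening of the monosubstituted oxirane at its unsubstituted carbon forms the C3–C4 bond without touching C2, whose descriptor becomes R only because the new alkyl branch ranks below the benzyl carbon in the sequence rules.

Step 5
Reactants: 8 (R)-1-phenyltridecan-2-ol
Product: 9 (R)-1-phenyltridecan-2-yl acetate
Conditions: Ac2O, pyridine, DMAP (cat.), CH2Cl2, 0 °C to rt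
Reagents that add atoms: acetic anhydride, CC(=O)OC(C)=O
Why: DMAP-catalysed O-acylation of the secondary alcohol by the anhydride takes place at oxygen with retention at C2.

Step 6
Reactants: 9 (R)-1-phenyltridecan-2-yl acetate; 10 bis(pinacolato)diboron
Product: 12 (R)-1-[3,5-bis(4,4,5,5-tetramethyl-1,3,2-dioxaborolan-2-yl)phenyl]tridecan-2-yl acetate, via meta monoboronate 11 (not isolated)
Conditions: 10 (2.5 equiv), [Ir(OMe)(C8H12)]2 (3 mol%; C8H12 = 1,5-cyclooctadiene), 4,4'-di-tert-butyl-2,2'-bipyridine (6 mol%), cyclohexane, 80 °C, under Ar; chromatography on silica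
Reagents that add atoms: none
Why: The iridium precursor, the bipyridine and 10 give a tris(boryl) complex of trivalent iridium that opens one site, cleaves an aryl C–H bond to a pentavalent iridium aryl hydride and then forms the aryl–boron bond by reductive elimination, 10 restoring the tris(boryl) species. The closest known reaction type is the iridium/bipyridine-catalysed steric C–H borylation of alkylbenzenes, including its exhaustive form that takes monosubstituted benzenes to 3,5-bis(boronates). No ring closes and no stereocentre is formed; C2 is remote, and the secondary acetate is inert and cannot steer the metal to an ortho C–H bond because the bidentate ligand leaves a single free coordination site. The selectivity required is positional: the branched chain at Ar-C1 shuts Ar-C2 and Ar-C6, the first boron enters at Ar-C3 to give 11, and in 11 the C–H bond at Ar-C5 is the only one without an ortho neighbour, so the second boron can go nowhere else. Material that reacts first at Ar-C4 (expected at about the statistical share of one reactive C–H in three) ends as a monoboronate with no unhindered C–H bond left; it differs from 12 by a whole boronate group, should separate on silica, and can be returned to 9 by protodeboronation. The excess of 10 and the mild activation of 11 by its boryl group should carry all meta-borylated material through to 12.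

Step 7
Reactants: 12 (R)-1-[3,5-bis(4,4,5,5-tetramethyl-1,3,2-dioxaborolan-2-yl)phenyl]tridecan-2-yl acetate
Product: 14 (R)-1-(3,5-dihydroxyphenyl)tridecan-2-yl acetate, via hydroxy boronate 13 (not isolated)
Conditions: KHSO5 (as the triple salt 2KHSO5·KHSO4·K2SO4; 2.2 equiv of KHSO5), acetone/H2O, 0 °C to rt, about 15 min; aq. NaHSO3
Reagents that add atoms: potassium peroxymonosulfate, [K+].[O-]S(=O)(=O)OO
Why: Oxidative ipso-hydroxylation of aryl boronates, in which the peroxide oxygen of KHSO5 adds to boron, the aryl group shifts from boron to oxygen with loss of sulfate and the aryl borate is hydrolysed, happens twice, while the weakly acidic medium and short contact time leave the secondary acetate and the remote C2 centre untouched.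

**Compound list**

1 | L-phenylalanine, (S)-2-amino-3-phenylpropanoic acid | N[C@@H](Cc1ccccc1)C(=O)O | starting material
2 | (S)-2-hydroxy-3-phenylpropanoic acid | O[C@@H](Cc1ccccc1)C(=O)O | intermediate
3 | (S)-3-phenylpropane-1,2-diol | O[C@@H](Cc1ccccc1)CO | intermediate
4 | (S)-2-hydroxy-3-phenylpropyl 4-methylbenzenesulfonate | O[C@@H](Cc1ccccc1)COS(=O)(=O)c1ccc(C)cc1 | intermediate, not isolated
5 | (S)-2-benzyloxirane | c1ccccc1C[C@H]1CO1 | intermediate
6 | 1-bromodecane | CCCCCCCCCCBr | starting material
7 | decylmagnesium bromide | CCCCCCCCCC[Mg]Br | intermediate, not isolated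
8 | (R)-1-phenyltridecan-2-ol | CCCCCCCCCCC[C@H](Cc1ccccc1)O | intermediate
9 | (R)-1-phenyltridecan-2-yl acetate | CCCCCCCCCCC[C@H](Cc1ccccc1)OC(C)=O | intermediate
10 | bis(pinacolato)diboron | CC1(C)OB(OC1(C)C)B1OC(C)(C)C(C)(C)O1 | starting material
11 | (R)-1-[3-(4,4,5,5-tetramethyl-1,3,2-dioxaborolan-2-yl)phenyl]tridecan-2-yl acetate | CCCCCCCCCCC[C@H](Cc1cccc(B2OC(C)(C)C(C)(C)O2)c1)OC(C)=O | intermediate, not isolated
12 | (R)-1-[3,5-bis(4,4,5,5-tetramethyl-1,3,2-dioxaborolan-2-yl)phenyl]tridecan-2-yl acetate | CCCCCCCCCCC[C@H](Cc1cc(B2OC(C)(C)C(C)(C)O2)cc(B2OC(C)(C)C(C)(C)O2)c1)OC(C)=O | intermediate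
13 | (R)-1-[3-hydroxy-5-(4,4,5,5-tetramethyl-1,3,2-dioxaborolan-2-yl)phenyl]tridecan-2-yl acetate | CCCCCCCCCCC[C@H](Cc1cc(O)cc(B2OC(C)(C)C(C)(C)O2)c1)OC(C)=O | intermediate, not isolated
14 | (R)-1-(3,5-dihydroxyphenyl)tridecan-2-yl acetate | CCCCCCCCCCC[C@H](Cc1cc(O)cc(O)c1)OC(C)=O | target

**Count**

Total step count: 7. Longest linear sequence: 7 steps (1 to 14).

**Steps most likely to fail**

Step 6. First C–H cleavage para to the chain diverts material into a boronate that cannot react further, and a stalled second borylation leaves meta monoboronate, so the bis(boronate) may be obtained in low recovery or be hard to free from its congeners. The fallback sets out from decylmagnesium bromide 7 and returns at 14, carrying both phenol oxygens on the arene from the start.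
- Reagent 7 is added under CuI catalysis in THF at −40 °C to commercial (R)-epichlorohydrin (ClC[C@H]1CO1), attacking the oxirane CH2 to give (R)-1-chlorotridecan-2-ol F1.
- NaOH in aqueous THF closes F1 to (R)-2-undecyloxirane F2.
- Commercial 1-bromo-3,5-bis(benzyloxy)benzene is converted with Mg in THF into 3,5-bis(benzyloxy)phenylmagnesium bromide F3.
- F3 opens F2 at the terminal carbon under CuI catalysis to give (R)-1-[3,5-bis(benzyloxy)phenyl]tridecan-2-ol F4.
- Ac2O, pyridine and DMAP give (R)-1-[3,5-bis(benzyloxy)phenyl]tridecan-2-yl acetate F5.
- H2 over Pd on carbon in EtOAc removes both benzyl ethers without touching the alkyl acetate and gives 14.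

Step 7. Over-oxidation of the electron-rich resorcinol ring as it forms, or partial loss of the C2 acetate in the acidic aqueous medium, may give mixtures. The fallback sets out from 12 and returns at 14. It gives up the acetate during the oxidation and tells the esters apart afterwards.
- H2O2 with aq. NaOH in THF/MeOH, run until the acetate is fully saponified, converts 12 into (R)-5-(2-hydroxytridecyl)benzene-1,3-diol F6.
- Ac2O, pyridine and DMAP give the triacetate (R)-5-(2-acetoxytridecyl)-1,3-phenylene diacetate F7.
- NH4OAc in aqueous MeOH at rt cleaves only the two aryl acetates, whose phenoxide leaving groups make them far more labile than the alkyl acetate, and gives 14.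

Step 4. MgBr2 from the Schlenk equilibrium may open the oxirane to a bromohydrin or trigger a hydride shift to a carbonyl compound that then adds the Grignard reagent, and Wurtz coupling during Grignard formation lowers the titre. The fallback sets out from 5 and returns at 8, forming the C3–C4 bond with an acetylide instead.
- Commercial dec-1-yne (CCCCCCCCC#C) and n-BuLi in THF at −78 °C give lithium dec-1-ynide F8.
- With BF3·OEt2, F8 opens 5 at the terminal carbon to give (S)-1-phenyltridec-4-yn-2-ol F9. Its geometry is that of 8; the descriptor reads S only because the propargylic carbon outranks the benzylic one.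
- H2 over Pd on carbon in EtOAc saturates the triple bond and gives 8.

Further compounds
F1 | step 6 | (R)-1-chlorotridecan-2-ol | CCCCCCCCCCC[C@H](CCl)O
F2 | step 6 | (R)-2-undecyloxirane | CCCCCCCCCCC[C@@H]1CO1
F3 | step 6 | 3,5-bis(benzyloxy)phenylmagnesium bromide | Br[Mg]c1cc(OCc2ccccc2)cc(OCc2ccccc2)c1
F4 | step 6 | (R)-1-[3,5-bis(benzyloxy)phenyl]tridecan-2-ol | CCCCCCCCCCC[C@H](Cc1cc(OCc2ccccc2)cc(OCc2ccccc2)c1)O
F5 | step 6 | (R)-1-[3,5-bis(benzyloxy)phenyl]tridecan-2-yl acetate | CCCCCCCCCCC[C@H](Cc1cc(OCc2ccccc2)cc(OCc2ccccc2)c1)OC(C)=O
F6 | step 7 | (R)-5-(2-hydroxytridecyl)benzene-1,3-diol | CCCCCCCCCCC[C@H](Cc1cc(O)cc(O)c1)O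
F7 | step 7 | (R)-5-(2-acetoxytridecyl)-1,3-phenylene diacetate | CCCCCCCCCCC[C@H](Cc1cc(OC(C)=O)cc(OC(C)=O)c1)OC(C)=O
F8 | step 4 | lithium dec-1-ynide | [Li]C#CCCCCCCCC
F9 | step 4 | (S)-1-phenyltridec-4-yn-2-ol | CCCCCCCCC#CC[C@H](Cc1ccccc1)O
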